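**Retrosynthet­ic overview**
1. Target 18 ⇒ jaeschkeanadiol 16 + 3,4‑dimethoxybenzoyl chloride 17 (acylation of the secondary C6–OH only).
2. Seven‑membered ring (formed last) ⇒ ring‑closing metathesis of the C1‑allyl and C6‑methallyl groups of cyclopentane diol 15; C6 comes from chelation‑controlled methallylation of β‑hydroxy aldehyde 13.
3. Five‑membered ring (formed first) ⇒ Wolff ring contraction of the six‑membered diazo ketone 9 (C4 migrates to C5 with retention).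
4. Quaternary C1 (C1–C10 bond) ⇒ anionic oxy‑Cope [3,3] rearrangement of allyl carbinol 5, the allyl group having been placed anti to the axial silyloxy group of enone 3.
5. Enone 3 ⇒ allylic oxidation of (S)‑(+)‑terpinen‑4‑ol 1, which supplies C4 (OH, iPr), C1–C6 and the C1 methyl.

Assumption: enantiopure (S)‑(+)‑terpinen‑4‑ol is purchasable; atom labels C1–C10 are daucane numbering (C1 = CMe, C4 = C(OH)iPr, C5 = ring‑fusion CH, C6 = CH–O, C8=C9 = alkene).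

**Step 1**
Reactants: 1 (S)‑(+)‑terpinen‑4‑ol, (1S)‑4‑methyl‑1‑(propan‑2‑yl)cyclohex‑3‑en‑1‑ol
Product: 2 triethyl{[(1S)‑4‑methyl‑1‑(propan‑2‑yl)cyclohex‑3‑en‑1‑yl]oxy}silane
Conditions: Et3SiOTf, 2,6‑lutidine, CH2Cl2, 0 °C to rt
Reagents that add atoms: triethylsilyl trifluoromethanesulfonate, CC[Si](CC)(CC)OS(=O)(=O)C(F)(F)F
Why: Silyl triflate silylation of the hindered tertiary alcohol gives a bulky, non‑chelating ether that is needed to steer step 3; the stereocentre is untouched.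

**Step 2**
Reactants: 2 triethyl{[(1S)‑4‑methyl‑1‑(propan‑2‑yl)cyclohex‑3‑en‑1‑yl]oxy}silane
Product: 3 (6R)‑3‑methyl‑6‑(propan‑2‑yl)‑6‑[(triethylsilyl)oxy]cyclohex‑2‑en‑1‑one
Conditions: t‑BuOOH (5 equiv), Rh2(C6H10NO)4 [dirhodium tetrakis(caprolactamate)] (1 mol %), K2CO3, CH2Cl2, rt
Reagents that add atoms: tert‑butyl hydroperoxide, CC(C)(C)OO
Why: Radical allylic C–H oxidation should occur at the CH2 next to the unsubstituted vinyl carbon, because that gives the more substituted allyl radical (as in 5‑ene steroids to 7‑ketones), giving the β‑methyl enone without touching the carbinol centre.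

**Step 3**
Reactants: 3 (6R)‑3‑methyl‑6‑(propan‑2‑yl)‑6‑[(triethylsilyl)oxy]cyclohex‑2‑en‑1‑one; 4 allylmagnesium bromide
Product: 5 (1R,6R)‑3‑methyl‑6‑(propan‑2‑yl)‑1‑(prop‑2‑en‑1‑yl)‑6‑[(triethylsilyl)oxy]cyclohex‑2‑en‑1‑ol
Conditions: THF, −78 °C; aq. NH4Cl
Reagents that add atoms: none
Why: Grignard 1,2‑addition: in the half‑chair with iPr equatorial and OSiEt3 axial, the reagent attacks axially and anti to the C–O bond (polar Felkin–Anh/Cornforth, no chelation), so the allyl group ends trans to OSiEt3.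

**Step 4**
Reactants: 5 (1R,6R)‑3‑methyl‑6‑(propan‑2‑yl)‑1‑(prop‑2‑en‑1‑yl)‑6‑[(triethylsilyl)oxy]cyclohex‑2‑en‑1‑ol
Product: 7 (2R,5R)‑2‑hydroxy‑5‑methyl‑2‑(propan‑2‑yl)‑5‑(prop‑2‑en‑1‑yl)cyclohexan‑1‑one, via silyl ketone 6 (not isolated)
Conditions: KH, 18‑crown‑6, THF, 0 °C to rt; AcOH (2 equiv); then Bu4NF, rt
Reagents that add atoms: none
Why: Anionic oxy‑Cope ([3,3]‑sigmatropic) rearrangement moves the axial allyl group suprafacially, on the face it already occupies, to the β‑carbon; this forms the C1–C10 bond and the quaternary centre with allyl trans to oxygen and cis to iPr, and fluoride then removes the silyl group (collecting any O‑to‑O silyl‑migrated material).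

**Step 5**
Reactants: 7 (2R,5R)‑2‑hydroxy‑5‑methyl‑2‑(propan‑2‑yl)‑5‑(prop‑2‑en‑1‑yl)cyclohexan‑1‑one
Product: 9 (2R,5R)‑6‑diazo‑2‑hydroxy‑5‑methyl‑2‑(propan‑2‑yl)‑5‑(prop‑2‑en‑1‑yl)cyclohexan‑1‑one, via trifluoroacetyl ketone 8 (not isolated)
Conditions: LiN(SiMe3)2 (2.2 equiv), THF, −78 °C; CF3CO2CH2CF3; then MeSO2N3, Et3N, H2O, MeCN, rt
Reagents that add atoms: methanesulfonyl azide, CS(=O)(=O)N=[N+]=[N-]; 2,2,2‑trifluoroethyl trifluoroacetate, O=C(OCC(F)(F)F)C(F)(F)F (its CF3CO group is carried only by 8)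
Why: Detrifluoroacetylative (Regitz‑type) diazo transfer at the only enolisable α‑carbon; no stereocentre is involved.

**Step 6**
Reactants: 9 (2R,5R)‑6‑diazo‑2‑hydroxy‑5‑methyl‑2‑(propan‑2‑yl)‑5‑(prop‑2‑en‑1‑yl)cyclohexan‑1‑one
Product: 11 methyl (1S,2R,5R)‑2‑hydroxy‑5‑methyl‑2‑(propan‑2‑yl)‑5‑(prop‑2‑en‑1‑yl)cyclopentane‑1‑carboxylate, via ketene 10 (not isolated)
Conditions: hν (medium‑pressure Hg lamp, Pyrex), MeOH, 0 °C to rt
Reagents that add atoms: methanol, CO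
Why: Photochemical Wolff rearrangement: N2 loss with a concerted 1,2‑shift of the carbinol carbon (retention) forms the C4–C5 bond and contracts the ring; MeOH traps the ketene, protonating C5 from the less hindered face (ester trans to OH expected; either epimer converges in step 7).

**Step 7**
Reactants: 11 methyl (1S,2R,5R)‑2‑hydroxy‑5‑methyl‑2‑(propan‑2‑yl)‑5‑(prop‑2‑en‑1‑yl)cyclopentane‑1‑carboxylate
Product: 13 (1R,2R,5R)‑2‑hydroxy‑5‑methyl‑2‑(propan‑2‑yl)‑5‑(prop‑2‑en‑1‑yl)cyclopentane‑1‑carbaldehyde, via epimeric aldehyde 12 (not isolated)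
Conditions: i‑Bu2AlH (2.2 equiv), CH2Cl2, −78 °C; aq. KNaC4H4O6; then Et3N, CH2Cl2, rt
Reagents that add atoms: none
Why: Partial ester reduction through a chelated aluminium hemiacetal, then base epimerisation at the α‑carbon to the thermodynamically preferred aldehyde (CHO cis to OH and H‑bonded, trans to iPr and allyl), which sets C5.

**Step 8**
Reactants: 13 (1R,2R,5R)‑2‑hydroxy‑5‑methyl‑2‑(propan‑2‑yl)‑5‑(prop‑2‑en‑1‑yl)cyclopentane‑1‑carbaldehyde; 14 (2‑methylallyl)magnesium chloride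
Product: 15 (1R,2S,3R)‑2‑[(1S)‑1‑hydroxy‑3‑methylbut‑3‑en‑1‑yl]‑3‑methyl‑1‑(propan‑2‑yl)‑3‑(prop‑2‑en‑1‑yl)cyclopentan‑1‑ol
Conditions: 14 (2.5 equiv), THF, −78 °C; aq. NH4Cl
Reagents that add atoms: none
Why: Chelation‑controlled Grignard addition (Cram chelate): the magnesium alkoxide of the cis tertiary OH binds the aldehyde oxygen and the reagent attacks the exposed face away from the ring, giving the (S)‑carbinol at C6.

**Step 9**
Reactants: 15 (1R,2S,3R)‑2‑[(1S)‑1‑hydroxy‑3‑methylbut‑3‑en‑1‑yl]‑3‑methyl‑1‑(propan‑2‑yl)‑3‑(prop‑2‑en‑1‑yl)cyclopentan‑1‑ol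
Product: 16 jaeschkeanadiol, (3R,3aS,4S,8aR)‑6,8a‑dimethyl‑3‑(propan‑2‑yl)‑1,2,3,3a,4,5,8,8a‑octahydroazulene‑3,4‑diol
Conditions: second‑generation Grubbs catalyst RuCl2(=CHPh)(PCy3)(H2IMes) (5 mol %), CH2Cl2 (5 mM), 40 °C
Reagents that add atoms: none
Why: Ring‑closing metathesis of the allyl and methallyl groups closes the trans‑fused seven‑membered ring with the trisubstituted C8=C9 alkene; no stereocentre is touched.

**Step 10**
Reactants: 16 jaeschkeanadiol; 17 3,4‑dimethoxybenzoyl chloride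
Product: 18 (3R,3aS,4S,8aR)‑3‑hydroxy‑6,8a‑dimethyl‑3‑(propan‑2‑yl)‑1,2,3,3a,4,5,8,8a‑octahydroazulen‑4‑yl 3,4‑dimethoxybenzoate (target)
Conditions: Et3N, DMAP (cat.), CH2Cl2, 0 °C to rt
Reagents that add atoms: none
Why: DMAP‑catalysed acylation takes the secondary C6–OH; the hindered tertiary C4–OH does not react.

**Compound list**
1 | (S)‑(+)‑terpinen‑4‑ol | CC1=CC[C@](O)(C(C)C)CC1 | starting material
2 | triethyl{[(1S)‑4‑methyl‑1‑(propan‑2‑yl)cyclohex‑3‑en‑1‑yl]oxy}silane | CC1=CC[C@](O[Si](CC)(CC)CC)(C(C)C)CC1 | intermediate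
3 | (6R)‑3‑methyl‑6‑(propan‑2‑yl)‑6‑[(triethylsilyl)oxy]cyclohex‑2‑en‑1‑one | CC1=CC(=O)[C@](O[Si](CC)(CC)CC)(C(C)C)CC1 | intermediate
4 | allylmagnesium bromide | C=CC[Mg]Br | starting material
5 | (1R,6R)‑3‑methyl‑6‑(propan‑2‑yl)‑1‑(prop‑2‑en‑1‑yl)‑6‑[(triethylsilyl)oxy]cyclohex‑2‑en‑1‑ol (allyl trans to OSiEt3) | CC1=C[C@](O)(CC=C)[C@](O[Si](CC)(CC)CC)(C(C)C)CC1 | intermediate
6 | (2R,5R)‑5‑methyl‑2‑(propan‑2‑yl)‑5‑(prop‑2‑en‑1‑yl)‑2‑[(triethylsilyl)oxy]cyclohexan‑1‑one | C=CC[C@@]1(C)CC[C@@](O[Si](CC)(CC)CC)(C(C)C)C(=O)C1 | intermediate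
7 | (2R,5R)‑2‑hydroxy‑5‑methyl‑2‑(propan‑2‑yl)‑5‑(prop‑2‑en‑1‑yl)cyclohexan‑1‑one | C=CC[C@@]1(C)CC[C@@](O)(C(C)C)C(=O)C1 | intermediate
8 | (2R,5R,6Z)‑2‑hydroxy‑5‑methyl‑2‑(propan‑2‑yl)‑5‑(prop‑2‑en‑1‑yl)‑6‑(2,2,2‑trifluoro‑1‑hydroxyethylidene)cyclohexan‑1‑one | C=CC[C@@]1(C)CC[C@@](O)(C(C)C)C(=O)/C1=C(\O)C(F)(F)F | intermediate
9 | (2R,5R)‑6‑diazo‑2‑hydroxy‑5‑methyl‑2‑(propan‑2‑yl)‑5‑(prop‑2‑en‑1‑yl)cyclohexan‑1‑one | C=CC[C@@]1(C)CC[C@@](O)(C(C)C)C(=O)C1=[N+]=[N-] | intermediate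
10 | [(2R,5R)‑2‑hydroxy‑5‑methyl‑2‑(propan‑2‑yl)‑5‑(prop‑2‑en‑1‑yl)cyclopentylidene]methanone (ketene) | C=CC[C@@]1(C)CC[C@@](O)(C(C)C)C1=C=O | intermediate
11 | methyl (1S,2R,5R)‑2‑hydroxy‑5‑methyl‑2‑(propan‑2‑yl)‑5‑(prop‑2‑en‑1‑yl)cyclopentane‑1‑carboxylate (ester trans to OH) | C=CC[C@@]1(C)CC[C@@](O)(C(C)C)[C@H]1C(=O)OC | intermediate
12 | (1S,2R,5R)‑2‑hydroxy‑5‑methyl‑2‑(propan‑2‑yl)‑5‑(prop‑2‑en‑1‑yl)cyclopentane‑1‑carbaldehyde (CHO trans to OH) | C=CC[C@@]1(C)CC[C@@](O)(C(C)C)[C@H]1C=O | intermediate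
13 | (1R,2R,5R)‑2‑hydroxy‑5‑methyl‑2‑(propan‑2‑yl)‑5‑(prop‑2‑en‑1‑yl)cyclopentane‑1‑carbaldehyde (CHO cis to OH and Me) | C=CC[C@@]1(C)CC[C@@](O)(C(C)C)[C@@H]1C=O | intermediate
14 | (2‑methylallyl)magnesium chloride | CC(=C)C[Mg]Cl | starting material
15 | (1R,2S,3R)‑2‑[(1S)‑1‑hydroxy‑3‑methylbut‑3‑en‑1‑yl]‑3‑methyl‑1‑(propan‑2‑yl)‑3‑(prop‑2‑en‑1‑yl)cyclopentan‑1‑ol | C=CC[C@@]1(C)CC[C@@](O)(C(C)C)[C@@H]1[C@@H](O)CC(C)=C | intermediate
16 | jaeschkeanadiol, (3R,3aS,4S,8aR)‑6,8a‑dimethyl‑3‑(propan‑2‑yl)‑1,2,3,3a,4,5,8,8a‑octahydroazulene‑3,4‑diol | O[C@H]1CC(C)=CC[C@@]2(C)CC[C@@](O)(C(C)C)[C@H]12 | intermediate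
17 | 3,4‑dimethoxybenzoyl chloride | COc1ccc(C(=O)Cl)cc1OC | starting material
18 | (3R,3aS,4S,8aR)‑3‑hydroxy‑6,8a‑dimethyl‑3‑(propan‑2‑yl)‑1,2,3,3a,4,5,8,8a‑octahydroazulen‑4‑yl 3,4‑dimethoxybenzoate | COc1ccc(C(=O)O[C@H]2CC(C)=CC[C@@]3(C)CC[C@@](O)(C(C)C)[C@H]23)cc1OC | target

**Totals:** 10 steps; longest linear sequence 10 steps (1 → 18).

**Steps most likely to fail, with fallbacks**

Step 2 (regiochemistry of the allylic oxidation; the other allylic CH2 or over‑oxidation may compete). The fallback sets out from 2 and returns at 3, building the enone by oxygen transposition. Epoxidation of 2 (mCPBA, NaHCO3, CH2Cl2) gives the epoxide of 2 with the oxirane anti to OSiEt3, F1. PhSeNa [(PhSe)2, NaBH4, EtOH] opens it at the secondary carbon to the trans hydroxy selenide F2. H2O2 oxidation gives the selenoxide F3, which can only syn‑eliminate away from the fully substituted carbinol carbon, giving the tertiary allylic alcohol F4. Pyridinium chlorochromate, (C5H5NH)[CrO3Cl], then effects the oxidative 1,3‑transposition (Babler–Dauben) to 3.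

Step 3 (face selectivity of the allyl Grignard addition, which step 4 relays to C1; allylmagnesium reagents can be poorly selective). The fallback sets out from 3 and returns at 7, by‑passing 5. It uses direct conjugate allylation, where stereoelectronic axial attack at the β‑carbon is trans to the axial OSiEt3: 4 with CuBr·SMe2, LiCl and Me3SiCl in THF at −78 °C gives the trimethylsilyl enol ether of 6, F5. Bu4NF/AcOH then removes both silyl groups to give 7.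

Step 8 (chelation control at C6; the magnesium aldolate may also undergo retro‑aldol cleavage). The fallback sets out from 13 and returns at 18. If the addition favours the other carbinol epimer, that diol, the (1R)‑hydroxy epimer of 15, F6, is cyclised with the same catalyst to 6‑epi‑jaeschkeanadiol F7. F7 is then esterified with inversion by a Mitsunobu reaction (3,4‑dimethoxybenzoic acid, PPh3, DIAD, toluene), which gives 18 directly.

**Further compounds**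
F1 | step 2 | epoxide of 2, oxirane anti to OSiEt3: triethyl{[6‑methyl‑3‑(propan‑2‑yl)‑7‑oxabicyclo[4.1.0]heptan‑3‑yl]oxy}silane | C[C@]12CC[C@@](O[Si](CC)(CC)CC)(C(C)C)C[C@H]1O2
F2 | step 2 | 1‑methyl‑2‑(phenylselanyl)‑4‑(propan‑2‑yl)‑4‑[(triethylsilyl)oxy]cyclohexan‑1‑ol (OH and SePh trans; OH trans to OSiEt3) | C[C@]1(O)CC[C@@](O[Si](CC)(CC)CC)(C(C)C)C[C@@H]1[Se]c1ccccc1
F3 | step 2 | selenoxide of F2 (both Se epimers) | C[C@]1(O)CC[C@@](O[Si](CC)(CC)CC)(C(C)C)C[C@@H]1[Se](=O)c1ccccc1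
F4 | step 2 | 1‑methyl‑4‑(propan‑2‑yl)‑4‑[(triethylsilyl)oxy]cyclohex‑2‑en‑1‑ol (OH trans to OSiEt3) | C[C@]1(O)CC[C@@](O[Si](CC)(CC)CC)(C(C)C)C=C1
F5 | step 3 | trimethylsilyl enol ether of 6 | C=CC[C@@]1(C)CC[C@@](O[Si](CC)(CC)CC)(C(C)C)C(O[Si](C)(C)C)=C1
F6 | step 8 | (1R,2S,3R)‑2‑[(1R)‑1‑hydroxy‑3‑methylbut‑3‑en‑1‑yl]‑3‑methyl‑1‑(propan‑2‑yl)‑3‑(prop‑2‑en‑1‑yl)cyclopentan‑1‑ol | C=CC[C@@]1(C)CC[C@@](O)(C(C)C)[C@@H]1[C@H](O)CC(C)=C
F7 | step 8 | 6‑epi‑jaeschkeanadiol, (3R,3aS,4R,8aR)‑6,8a‑dimethyl‑3‑(propan‑2‑yl)‑1,2,3,3a,4,5,8,8a‑octahydroazulene‑3,4‑diol | O[C@@H]1CC(C)=CC[C@@]2(C)CC[C@@](O)(C(C)C)[C@H]12
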